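**Plan**

1. Numbering follows the chromene core of the target: O-1, C-2/C-3 (cis-dimethyl), C-4 (ketone), C-4a, C-5 (enol), C-6 (side chain), C-7 (ketone), C-8 (quaternary), C-8a.
2. Retrosynthetic cuts, in order: tert-butyl ester; C-5–C-6 (Dieckmann); C-4a–C-8a (O→C acyl shift with recyclisation); C-4–C-4a (ester-enolate Claisen on a Weinreb amide); C-8–prenyl and C-8–lavandulyl (two alkylations); O-1–C-8a (ester from an acylketene); C-7–C-8 (acyl Meldrum's acid).
3. Enabling feature: C-8a is an enol-ether carbon held between O-1 and the non-enolisable quaternary C-8, so it is a carboxyl-level carbon that can be carried as the ester of the C-2 alcohol. C-4a is the central carbon of a 1,3-dicarbonyl (C-4 ketone, C-5 carboxyl), and the two meet through a six-membered transition state.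
4. Forward: the open chain is assembled on the O-1–C-8a ester, the dihydropyranone ring is closed first (step 12) and the carbocycle second (step 13). Because C-5 is still an ester when O-1 recloses, O-1 can only end on C-8a.
5. Stereochemistry: C-2/C-3 from an Evans syn-aldol, the benzylic centre from desymmetrisation of 3-phenylglutaric anhydride, the lavandulyl centre from (R)-lavandulol, C-8 from a catalyst-controlled phase-transfer prenylation.

Key step: step 12

Assumption: (R)-lavandulol is bought as the single enantiomer, and in steps 3 and 10 the catalyst antipode that delivers the drawn configuration is the one used (the quinine-derived and the (S,S) catalysts are written as the working choice).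

**Route**

Step 1
Reactants: 1 (S)-4-benzyl-3-propanoyl-1,3-oxazolidin-2-one; 2 acetaldehyde
Product: 3 (S)-4-benzyl-3-[(2S,3R)-3-hydroxy-2-methylbutanoyl]-1,3-oxazolidin-2-one
Conditions: Bu2BOTf, i-Pr2NEt, CH2Cl2, −78 → 0 °C; then pH 7 buffer, MeOH, H2O2, 0 °C
Reagents that add atoms: none
Why: Evans boron-mediated syn-aldol, in which the Z-boron enolate reacts through a Zimmerman–Traxler chair on the face away from the benzyl group and so sets (2S,3R), the future cis C-3/C-2 pair.

Step 2
Reactants: 3 (S)-4-benzyl-3-[(2S,3R)-3-hydroxy-2-methylbutanoyl]-1,3-oxazolidin-2-one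
Product: 4 (2S,3R)-3-hydroxy-N-methoxy-N,2-dimethylbutanamide
Conditions: MeNHOMe·HCl, AlMe3, CH2Cl2, −10 °C → rt; Rochelle salt work-up
Reagents that add atoms: N,O-dimethylhydroxylamine hydrochloride, CNOC.Cl
Why: Weinreb transamidation with the aluminium amide cleaves the exocyclic imide carbonyl without retro-aldol or epimerisation, and the amide is neither acidic enough to eliminate a β-acyloxy group nor electrophilic enough to be attacked by the stabilised enolates of steps 9 and 10.

Step 3
Reactants: 5 3-phenylglutaric anhydride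
Product: 6 (R)-5-(benzyloxy)-5-oxo-3-phenylpentanoic acid
Conditions: BnOH, quinine-derived bifunctional sulfonamide catalyst (10 mol%), MTBE, rt
Reagents that add atoms: benzyl alcohol, OCc1ccccc1
Why: Organocatalytic enantioselective alcoholysis (desymmetrisation) of a prochiral cyclic anhydride, in which the bifunctional cinchona catalyst activates one of the two enantiotopic carbonyls and fixes the benzylic centre.

Step 4
Reactants: 6 (R)-5-(benzyloxy)-5-oxo-3-phenylpentanoic acid
Product: 7 1-benzyl 5-tert-butyl (S)-3-phenylpentanedioate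
Conditions: tert-butyl 2,2,2-trichloroacetimidate, BF3·OEt2 (cat.), CH2Cl2/cyclohexane, rt
Reagents that add atoms: tert-butyl 2,2,2-trichloroacetimidate, CC(C)(C)OC(=N)C(Cl)(Cl)Cl
Why: Acid-catalysed tert-butylation of the free acid by the trichloroacetimidate leaves the benzyl ester and the stereocentre untouched (the descriptor changes only through the priority rules).

Step 5
Reactants: 7 1-benzyl 5-tert-butyl (S)-3-phenylpentanedioate
Product: 8 (S)-5-(tert-butoxy)-5-oxo-3-phenylpentanoic acid
Conditions: H2 (1 atm), Pd/C, EtOAc, rt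
Reagents that add atoms: none
Why: Hydrogenolysis of the benzyl ester frees the arm that becomes C-6/C-7 while the tert-butyl ester stays.

Step 6
Reactants: 8 (S)-5-(tert-butoxy)-5-oxo-3-phenylpentanoic acid; 9 Meldrum's acid
Product: 10 tert-butyl (S)-5-(2,2-dimethyl-4,6-dioxo-1,3-dioxan-5-yl)-5-oxo-3-phenylpentanoate
Conditions: DCC, DMAP, CH2Cl2, 0 °C → rt
Reagents that add atoms: none
Why: Carbodiimide-mediated C-acylation of Meldrum's acid gives the acyl Meldrum's acid, a storable acylketene precursor, and forms the future C-7–C-8 bond.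

Step 7
Reactants: 10 tert-butyl (S)-5-(2,2-dimethyl-4,6-dioxo-1,3-dioxan-5-yl)-5-oxo-3-phenylpentanoate; 4 (2S,3R)-3-hydroxy-N-methoxy-N,2-dimethylbutanamide
Product: 12 1-tert-butyl 7-[(2R,3S)-4-[methoxy(methyl)amino]-3-methyl-4-oxobutan-2-yl] (S)-5-oxo-3-phenylheptanedioate, via acylketene 11 (not isolated)
Conditions: toluene, 90 °C
Reagents that add atoms: none
Why: Thermal retro-[4+2] fragmentation of the acyl Meldrum's acid releases acetone and CO2, and the resulting acylketene is trapped by the secondary alcohol under neutral conditions, so the O-1–C-8a ester forms without touching C-2/C-3.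

Step 8
Reactants: 13 (R)-lavandulol
Product: 14 (R)-lavandulyl iodide
Conditions: PPh3, imidazole, I2, CH2Cl2, 0 °C → rt
Reagents that add atoms: iodine, II
Why: Appel-type iodination converts the primary homoallylic alcohol by SN2 at CH2 without involving the stereocentre.

Step 9
Reactants: 12 1-tert-butyl 7-[(2R,3S)-4-[methoxy(methyl)amino]-3-methyl-4-oxobutan-2-yl] (S)-5-oxo-3-phenylheptanedioate; 14 (R)-lavandulyl iodide
Product: 15 1-tert-butyl 7-[(2R,3S)-4-[methoxy(methyl)amino]-3-methyl-4-oxobutan-2-yl] (3S)-6-[(2S)-5-methyl-2-(prop-1-en-2-yl)hex-4-en-1-yl]-5-oxo-3-phenylheptanedioate (both C-6 epimers)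
Conditions: Cs2CO3, DMF, 45 °C
Reagents that add atoms: none
Why: SN2 C-alkylation of the β-keto ester enolate at its doubly activated methylene by the primary iodide; the new centre (future C-8) is epimerisable and is erased in the next step.

Step 10
Reactants: 15 the α-lavandulyl β-keto ester (both C-6 epimers); 16 prenyl bromide
Product: 17 1-tert-butyl 7-[(2R,3S)-4-[methoxy(methyl)amino]-3-methyl-4-oxobutan-2-yl] (3S,6R)-6-(3-methylbut-2-en-1-yl)-6-[(2S)-5-methyl-2-(prop-1-en-2-yl)hex-4-en-1-yl]-5-oxo-3-phenylheptanedioate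
Conditions: (S,S)-configured C2-symmetric N-spiro bis(binaphthyl)ammonium bromide with 3,4,5-trifluorophenyl groups (5 mol%), solid Cs2CO3, toluene, −20 → 0 °C
Reagents that add atoms: none
Why: Asymmetric phase-transfer alkylation, in which the chiral ammonium cation pairs with the trisubstituted enolate and shields one face, so prenyl bromide should set the quaternary centre (future C-8) under catalyst control with little bias expected from the remote centres.

Step 11
Reactants: 17 the quaternary β-keto ester Weinreb amide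
Product: 18 1-tert-butyl 7-[(2R,3S)-6-ethoxy-3-methyl-4,6-dioxohexan-2-yl] (3S,6R)-6-(3-methylbut-2-en-1-yl)-6-[(2S)-5-methyl-2-(prop-1-en-2-yl)hex-4-en-1-yl]-5-oxo-3-phenylheptanedioate
Conditions: EtOAc, LDA (3.5 equiv of enolate), THF, −78 °C; AcOH quench at −78 °C
Reagents that add atoms: ethyl acetate, CCOC(C)=O
Why: Claisen-type acylation of the lithium ester enolate by the Weinreb amide through its stable chelate forms C-4–C-4a; the excess enolate first enolises the hindered future C-7 ketone, which protects it, and the ester on the quaternary carbon and the tert-butyl ester are too hindered to compete.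

Step 12
Reactants: 18 the bis(β-keto ester)
Product: 20 tert-butyl (3S,6S)-6-[(2R,3S)-5-(ethoxycarbonyl)-2,3-dimethyl-4-oxo-3,4-dihydro-2H-pyran-6-yl]-9-methyl-6-[(2S)-5-methyl-2-(prop-1-en-2-yl)hex-4-en-1-yl]-5-oxo-3-phenyldec-8-enoate, via hydroxy tricarbonyl 19 (not isolated)
Conditions: NaH (1.1 equiv), THF, 0 → 45 °C; AcOH; then PPTS (cat.), toluene, 4 Å MS, 60 °C
Reagents that add atoms: none
Why: Sodium hydride converts the ethyl 3-oxoalkanoate unit into its C-4a enolate, which adds 6-exo-trig to the ester carbonyl C-8a that O-1 already carries, and collapse of the six-membered tetrahedral intermediate moves the acyl group from O-1 to C-4a to give the stabilised tricarbonyl enolate of 19. After acidification the freed C-2 hydroxyl adds back 6-exo-trig to the new C-8a ketone and loses water under PPTS, which closes the dihydropyranone as a vinylogous ester with the C-4a=C-8a bond in place. The closest known reaction type is the Baker–Venkataraman O→C acyl shift followed by chromone-type cyclodehydration, in its aliphatic β-acyloxy-ketone form, and the attack of a stabilised carbanion on an ester flanked by a quaternary carbon parallels Lacey–Dieckmann closures of α,α-disubstituted esters. No stereocentre is created: C-2 and C-3 are untouched because only the acyl C–O bond is cleaved, C-8 is non-enolisable, and the transient C-4a centre ends sp2. The step needs regioselectivity in the reclosure and gets it from the oxidation pattern, since C-5 is still an ester (weak acid ketalises a ketone far faster than it transesterifies a conjugated ester) and the C-7 ketone would require an eight-membered ring, so O-1 can only condense on C-8a. It also needs the acyl shift to beat β-elimination of the carboxylate and retro-Claisen cleavage at C-8, which one equivalent of a non-nucleophilic base should secure by keeping the molecule as the mono-enolate, in which the C-3 hydrogen is not acidic and no free alkoxide persists.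

Step 13
Reactants: 20 the dihydropyranone keto diester
Product: 21 tert-butyl (3S)-3-[(2R,3S,8S)-5-hydroxy-2,3-dimethyl-8-(3-methylbut-2-en-1-yl)-8-[(2S)-5-methyl-2-(prop-1-en-2-yl)hex-4-en-1-yl]-4,7-dioxo-3,4,7,8-tetrahydro-2H-chromen-6-yl]-3-phenylpropanoate
Conditions: LiHMDS (2.1 equiv), THF, −78 → −30 °C; AcOH quench at −78 °C
Reagents that add atoms: none
Why: Dieckmann condensation, in which the kinetic enolate of the CH2 ketone (C-6) attacks the ethyl ester held cis to it on the C-4a=C-8a double bond (6-exo-trig) and loss of ethoxide is driven by formation of the enolate of the vinylogous acid; low temperature and a bare excess of base protect the less stable cis C-3 centre from epimerisation.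

Step 14
Reactants: 21 the tert-butyl ester of the target
Product: 23 (3S)-3-[(2R,3S,8S)-5-hydroxy-2,3-dimethyl-8-(3-methylbut-2-en-1-yl)-8-[(2S)-5-methyl-2-(prop-1-en-2-yl)hex-4-en-1-yl]-4,7-dioxo-3,4,7,8-tetrahydro-2H-chromen-6-yl]-3-phenylpropanoic acid, via bis-silyl derivative 22 (not isolated)
Conditions: TMSOTf, 2,6-lutidine, CH2Cl2, 0 °C; then pH 5 aqueous buffer
Reagents that add atoms: trimethylsilyl trifluoromethanesulfonate, C[Si](C)(C)OS(=O)(=O)C(F)(F)F (silyl groups of 22, lost again on work-up)
Why: Silyl triflate-mediated cleavage of the tert-butyl ester (O-silylation, loss of isobutene) under lutidine buffering avoids protic acid, which would attack the prenyl and lavandulyl alkenes, and strong base, which would epimerise C-3; the aqueous work-up hydrolyses the silyl ester and silyl enol ether of 22.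

**Compound list**

1 | (S)-4-benzyl-3-propanoyl-1,3-oxazolidin-2-one | CCC(=O)N1[C@@H](Cc2ccccc2)COC1=O | starting material
2 | acetaldehyde | CC=O | starting material
3 | (S)-4-benzyl-3-[(2S,3R)-3-hydroxy-2-methylbutanoyl]-1,3-oxazolidin-2-one | O[C@H](C)[C@H](C)C(=O)N1[C@@H](Cc2ccccc2)COC1=O | intermediate
4 | (2S,3R)-3-hydroxy-N-methoxy-N,2-dimethylbutanamide | O[C@H](C)[C@H](C)C(=O)N(C)OC | intermediate
5 | 3-phenylglutaric anhydride (4-phenyloxane-2,6-dione) | O=C1CC(c2ccccc2)CC(=O)O1 | starting material
6 | (R)-5-(benzyloxy)-5-oxo-3-phenylpentanoic acid | O=C(OCc1ccccc1)C[C@@H](CC(=O)O)c1ccccc1 | intermediate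
7 | 1-benzyl 5-tert-butyl (S)-3-phenylpentanedioate | O=C(OCc1ccccc1)C[C@@H](CC(=O)OC(C)(C)C)c1ccccc1 | intermediate
8 | (S)-5-(tert-butoxy)-5-oxo-3-phenylpentanoic acid | OC(=O)C[C@@H](CC(=O)OC(C)(C)C)c1ccccc1 | intermediate
9 | Meldrum's acid (2,2-dimethyl-1,3-dioxane-4,6-dione) | CC1(C)OC(=O)CC(=O)O1 | starting material
10 | tert-butyl (S)-5-(2,2-dimethyl-4,6-dioxo-1,3-dioxan-5-yl)-5-oxo-3-phenylpentanoate (acyl Meldrum's acid, drawn as keto form) | CC1(C)OC(=O)C(C(=O)C[C@@H](CC(=O)OC(C)(C)C)c2ccccc2)C(=O)O1 | intermediate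
11 | acylketene, tert-butyl (S)-5,7-dioxo-3-phenylhept-6-enoate | O=C=CC(=O)C[C@@H](CC(=O)OC(C)(C)C)c1ccccc1 | intermediate
12 | 1-tert-butyl 7-[(2R,3S)-4-[methoxy(methyl)amino]-3-methyl-4-oxobutan-2-yl] (S)-5-oxo-3-phenylheptanedioate | O=C(CC(=O)C[C@@H](CC(=O)OC(C)(C)C)c1ccccc1)O[C@H](C)[C@H](C)C(=O)N(C)OC | intermediate
13 | (R)-lavandulol, (R)-5-methyl-2-(prop-1-en-2-yl)hex-4-en-1-ol | C=C(C)[C@@H](CC=C(C)C)CO | starting material
14 | (R)-lavandulyl iodide, (R)-1-iodo-5-methyl-2-(prop-1-en-2-yl)hex-4-ene | C=C(C)[C@@H](CC=C(C)C)CI | intermediate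
15 | 1-tert-butyl 7-[(2R,3S)-4-[methoxy(methyl)amino]-3-methyl-4-oxobutan-2-yl] (3S)-6-[(2S)-5-methyl-2-(prop-1-en-2-yl)hex-4-en-1-yl]-5-oxo-3-phenylheptanedioate, both C-6 epimers | C=C(C)[C@@H](CC=C(C)C)CC(C(=O)O[C@H](C)[C@H](C)C(=O)N(C)OC)C(=O)C[C@@H](CC(=O)OC(C)(C)C)c1ccccc1 | intermediate
16 | prenyl bromide (1-bromo-3-methylbut-2-ene) | CC(C)=CCBr | starting material
17 | 1-tert-butyl 7-[(2R,3S)-4-[methoxy(methyl)amino]-3-methyl-4-oxobutan-2-yl] (3S,6R)-6-(3-methylbut-2-en-1-yl)-6-[(2S)-5-methyl-2-(prop-1-en-2-yl)hex-4-en-1-yl]-5-oxo-3-phenylheptanedioate | C=C(C)[C@@H](CC=C(C)C)C[C@](C(=O)O[C@H](C)[C@H](C)C(=O)N(C)OC)(CC=C(C)C)C(=O)C[C@@H](CC(=O)OC(C)(C)C)c1ccccc1 | intermediate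
18 | 1-tert-butyl 7-[(2R,3S)-6-ethoxy-3-methyl-4,6-dioxohexan-2-yl] (3S,6R)-6-(3-methylbut-2-en-1-yl)-6-[(2S)-5-methyl-2-(prop-1-en-2-yl)hex-4-en-1-yl]-5-oxo-3-phenylheptanedioate | C=C(C)[C@@H](CC=C(C)C)C[C@](C(=O)O[C@H](C)[C@H](C)C(=O)CC(=O)OCC)(CC=C(C)C)C(=O)C[C@@H](CC(=O)OC(C)(C)C)c1ccccc1 | intermediate
19 | 1-tert-butyl 9-ethyl (3S,6R)-8-[(2S,3R)-3-hydroxy-2-methylbutanoyl]-6-(3-methylbut-2-en-1-yl)-6-[(2S)-5-methyl-2-(prop-1-en-2-yl)hex-4-en-1-yl]-5,7-dioxo-3-phenylnonanedioate (C-8 epimers, enolised) | C=C(C)[C@@H](CC=C(C)C)C[C@](C(=O)C(C(=O)OCC)C(=O)[C@@H](C)[C@@H](C)O)(CC=C(C)C)C(=O)C[C@@H](CC(=O)OC(C)(C)C)c1ccccc1 | intermediate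
20 | tert-butyl (3S,6S)-6-[(2R,3S)-5-(ethoxycarbonyl)-2,3-dimethyl-4-oxo-3,4-dihydro-2H-pyran-6-yl]-9-methyl-6-[(2S)-5-methyl-2-(prop-1-en-2-yl)hex-4-en-1-yl]-5-oxo-3-phenyldec-8-enoate | C=C(C)[C@@H](CC=C(C)C)C[C@](C1=C(C(=O)OCC)C(=O)[C@@H](C)[C@@H](C)O1)(CC=C(C)C)C(=O)C[C@@H](CC(=O)OC(C)(C)C)c1ccccc1 | intermediate
21 | tert-butyl (3S)-3-[(2R,3S,8S)-5-hydroxy-2,3-dimethyl-8-(3-methylbut-2-en-1-yl)-8-[(2S)-5-methyl-2-(prop-1-en-2-yl)hex-4-en-1-yl]-4,7-dioxo-3,4,7,8-tetrahydro-2H-chromen-6-yl]-3-phenylpropanoate | C=C(C)[C@@H](CC=C(C)C)C[C@]1(CC=C(C)C)C(=O)C([C@@H](CC(=O)OC(C)(C)C)c2ccccc2)=C(O)C2=C1O[C@H](C)[C@H](C)C2=O | intermediate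
22 | trimethylsilyl ester and 5-O-trimethylsilyl enol ether of 23 | C=C(C)[C@@H](CC=C(C)C)C[C@]1(CC=C(C)C)C(=O)C([C@@H](CC(=O)O[Si](C)(C)C)c2ccccc2)=C(O[Si](C)(C)C)C2=C1O[C@H](C)[C@H](C)C2=O | intermediate
23 | (3S)-3-[(2R,3S,8S)-5-hydroxy-2,3-dimethyl-8-(3-methylbut-2-en-1-yl)-8-[(2S)-5-methyl-2-(prop-1-en-2-yl)hex-4-en-1-yl]-4,7-dioxo-3,4,7,8-tetrahydro-2H-chromen-6-yl]-3-phenylpropanoic acid | C=C(C)[C@@H](CC=C(C)C)C[C@]1(CC=C(C)C)C(=O)C([C@@H](CC(=O)O)c2ccccc2)=C(O)C2=C1O[C@H](C)[C@H](C)C2=O | target

**Summary and risks**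

Total step count: 14. Longest linear sequence: 11 steps (5 → 6 → 7 → 8 → 10 → 12 → 15 → 17 → 18 → 20 → 21 → 23; steps 3–7 and 9–14).

Steps most likely to fail:

Step 12. The O→C acyl shift may lose to β-elimination of the carboxylate from the β-acyloxy ketone, to retro-Claisen cleavage at the quaternary carbon, or may stall at the hindered ester. The fallback sets out from 18 and comes back at 20, and generates the nucleophile as a latent, base-free enolate. The β-keto ester of 18 is silylated (TMSCl, Et3N) to the trimethylsilyl enol ether F1. A stoichiometric anhydrous fluoride source (TBAT, THF, −78 → 0 °C) then releases the tetrabutylammonium enolate, so the acyl shift should run at low temperature with no excess base. Acidification and the same PPTS treatment close the ring to 20.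

Step 10. Facial selectivity may be poor, through a mismatch between the catalyst and the chiral ester and lavandulyl groups, or through a loose ion pair with this non-tert-butyl ester. The fallback sets out from 15 and comes back at 17, and replaces catalyst control by a covalent auxiliary. Condensation of 15 with L-valine tert-butyl ester gives the enamino ester F2. Deprotonation with LDA and alkylation of the chelated lithio-enamine with prenyl bromide 16 gives the ketimine F3, and mild hydrolysis (aqueous AcOH/NaOAc) returns 17. The solvent (toluene versus THF/HMPA) or the antipodal auxiliary selects the face.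

Step 11. The ester enolate may add to the future C-7 ketone, followed by retro-Claisen cleavage of the quaternary β-keto ester, instead of reacting at the Weinreb amide. The fallback sets out from 17 and comes back at 18, and masks the ketone first. Kinetic enolisation and silylation (LiHMDS, TMSCl, THF, −78 °C) give the trimethylsilyl enol ether F4. The ester enolate is then added to the Weinreb amide, and the citric acid work-up hydrolyses the silyl enol ether to give 18.

Further compounds
F1 | step 12 | trimethylsilyl enol ether of the ethyl 3-oxoalkanoate unit of 18 | C=C(C)[C@@H](CC=C(C)C)C[C@](C(=O)O[C@H](C)[C@H](C)C(O[Si](C)(C)C)=CC(=O)OCC)(CC=C(C)C)C(=O)C[C@@H](CC(=O)OC(C)(C)C)c1ccccc1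
F2 | step 10 | enamino ester from 15 and L-valine tert-butyl ester | C=C(C)[C@@H](CC=C(C)C)CC(C(=O)O[C@H](C)[C@H](C)C(=O)N(C)OC)=C(N[C@@H](C(C)C)C(=O)OC(C)(C)C)C[C@@H](CC(=O)OC(C)(C)C)c1ccccc1
F3 | step 10 | α-prenylated ketimine (tert-butyl L-valinate imine of 17) | C=C(C)[C@@H](CC=C(C)C)C[C@](C(=O)O[C@H](C)[C@H](C)C(=O)N(C)OC)(CC=C(C)C)C(=N[C@@H](C(C)C)C(=O)OC(C)(C)C)C[C@@H](CC(=O)OC(C)(C)C)c1ccccc1
F4 | step 11 | trimethylsilyl enol ether of the future C-7 ketone of 17 | C=C(C)[C@@H](CC=C(C)C)C[C@](C(=O)O[C@H](C)[C@H](C)C(=O)N(C)OC)(CC=C(C)C)C(O[Si](C)(C)C)=C[C@@H](CC(=O)OC(C)(C)C)c1ccccc1
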